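Numbering is that of 1-benzofuran (O1, C2, C3, C3a, C4–C7, C7a); ring A is the carbocycle and ring B the dihydrofuran.
Enabling feature: in ring A, C5, C6, C7 and C7a are contiguous and each bears oxygen, so they map onto the four carbons of a squarate ester. The remaining pair C4–C3a maps onto an alkyne, so ring A is grown from a cyclobutenone (4 → 6).
Retrosynthetic cuts, in order: O1–C7a (carbonyl moved from C6 to C7a, + MeOH), O–CH3 at C5, C5–allyl, C3a–C7a (ring expansion), C4–C5 (acetylide addition), C2–C3 (propargylation).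
Forward: the chain C2–C3–C3a≡C4 is made first and joined to dimethyl squarate. Ring A then forms by thermal ring expansion to a benzoquinone, quaternary C5 by allyl addition and O-methylation, and ring B closes last.
Stereochemistry: C3 comes by chirality transfer from (R)-but-3-yn-2-ol. C2 comes from the anti-selective closed transition state of the same step, and its C–O bond is never broken afterwards. C5 comes by 1,4-induction from C3 in the allyl addition to the quinone.

Key step: step 5

Step 1
Reactants: 1 (R)-but-3-yn-2-ol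
Product: 2 (2R)-but-3-yn-2-yl methanesulfonate
Conditions: MsCl, Et3N, CH2Cl2, −78 → 0 °C
Reagents that add atoms: methanesulfonyl chloride CS(=O)(=O)Cl
Why: Sulfonylation at oxygen (mesylate formation) leaves the C–O bond and therefore the stereocentre untouched and provides the leaving group for step 2.

Step 2
Reactants: 2 (2R)-but-3-yn-2-yl methanesulfonate; 3 3,4,5-trimethoxybenzaldehyde
Product: 5 (1S,2S)-2-methyl-1-(3,4,5-trimethoxyphenyl)but-3-yn-1-ol, via allenyl(ethyl)zinc 4 (not isolated)
Conditions: Pd(OAc)2 (5 mol %), PPh3 (5 mol %), Et2Zn (3 equiv), THF, −78 → −20 °C; aq NH4Cl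
Reagents that add atoms: none
Why: Marshall propargylation, in which zerovalent palladium made in situ displaces the mesylate anti-SN2′, transmetalation gives the configurationally stable allenylzinc 4, and its syn-SE2′ addition through a closed transition state with the aryl group turned away from the allenyl methyl group should set C3 (net inversion of the carbinol carbon of 1) and C2 in the anti relation, any syn isomer being removed by chromatography.

Step 3
Reactants: 5 (1S,2S)-2-methyl-1-(3,4,5-trimethoxyphenyl)but-3-yn-1-ol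
Product: 6 triisopropylsilyl ether of 5
Conditions: i-Pr3SiOTf, 2,6-lutidine, CH2Cl2, 0 °C
Reagents that add atoms: triisopropylsilyl triflate CC(C)[Si](C(C)C)(C(C)C)OS(=O)(=O)C(F)(F)F
Why: Silyl ether formation at oxygen masks the acidic OH before the acetylide is made and installs the bulky group that later shields one quinone face, with no stereocentre touched.

Step 4
Reactants: 6 triisopropylsilyl ether of 5; 7 dimethyl squarate (3,4-dimethoxycyclobut-3-ene-1,2-dione)
Product: 9 4-hydroxy-2,3-dimethoxy-4-[(3S,4S)-3-methyl-4-(triisopropylsilyloxy)-4-(3,4,5-trimethoxyphenyl)but-1-yn-1-yl]cyclobut-2-en-1-one (both epimers at the ring carbinol), via lithium acetylide 8 (not isolated)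
Conditions: n-BuLi, THF, −78 °C; then 7, THF, −78 °C; aq NH4Cl
Reagents that add atoms: none
Why: 1,2-Addition of a lithium acetylide to one of the two equivalent carbonyl groups of a squarate ester forms C4–C5, and the mixture at the new carbinol centre does not matter because that carbon becomes planar in step 5.

Step 5
Reactants: 9 4-alkynyl-4-hydroxy-2,3-dimethoxycyclobutenone
Product: 12 2,3-dimethoxy-5-[(1S,2S)-1-(triisopropylsilyloxy)-1-(3,4,5-trimethoxyphenyl)propan-2-yl]cyclohexa-2,5-diene-1,4-dione, via enynylketene 10 (not isolated), via sigma-pi diradical 11 (not isolated)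
Conditions: toluene (degassed, dilute), 110 °C, Ar
Reagents that add atoms: none
Why: Heating cleaves the C5–C7a bond of the cyclobutenone by conrotatory 4π electrocyclic opening, the hydroxyl group turning outward (donor torquoselectivity) so that the alkynyl group ends cis to the ketene in 10. The ketene carbon C7a then bonds to the distal alkyne carbon C3a to give the six-membered diradical 11 (aryl radical at C4, phenoxyl on the C7a oxygen), and transfer of the hydroxyl hydrogen to C4 gives quinone 12, so the four-membered ring grows by the two alkyne carbons. The closest known reaction type is the Moore rearrangement of 4-alkynyl-4-hydroxycyclobutenones to 1,4-benzoquinones, driven by release of ring strain. The one ring closure is 6-endo-dig with respect to the alkyne. No new stereocentre is formed, the carbinol centre of 9 is erased, and C2 and C3 are spectators. The step needs 6-endo over 5-exo closure (which would give an alkylidenecyclopentenedione), and the plain alkyl substituent on C3a, which does not stabilise a vinyl radical, should secure it, while the position of all six ring substituents is fixed by the connectivity of 9.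

Step 6
Reactants: 12 2,3-dimethoxy-5-alkyl-1,4-benzoquinone
Product: 14 (4R)-4-hydroxy-2,3-dimethoxy-4-(prop-2-en-1-yl)-6-[(1S,2S)-1-(triisopropylsilyloxy)-1-(3,4,5-trimethoxyphenyl)propan-2-yl]cyclohexa-2,5-dien-1-one, via bromomagnesium alkoxide 13 (not isolated)
Conditions: allylMgBr (1.1 equiv), THF, −78 °C; aq NH4Cl at −78 °C
Reagents that add atoms: allylmagnesium bromide C=CC[Mg]Br
Why: 1,2-Addition of an allyl Grignard reagent to a p-benzoquinone (quinol synthesis) should go to the C5 carbonyl, flanked by C4–H, rather than to the C7a carbonyl next to the branched chain, and from the face opposite the CH(OSi-i-Pr3)Ar group, because A(1,3) strain holds C3–H in the ring plane syn to the C7a oxygen and so places that group under C4/C5 and only the methyl group over them, which sets C5 as R.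

Step 7
Reactants: 14 (4R)-quinol
Product: 15 (4R)-2,3,4-trimethoxy-4-(prop-2-en-1-yl)-6-[(1S,2S)-1-(triisopropylsilyloxy)-1-(3,4,5-trimethoxyphenyl)propan-2-yl]cyclohexa-2,5-dien-1-one
Conditions: MeI (excess), Ag2O, 4 Å MS, CH2Cl2, rt, dark
Reagents that add atoms: iodomethane CI
Why: Purdie methylation (MeI/Ag2O) works under neutral conditions, so the tertiary bis-allylic alcohol should be etherified without ionisation, retro-allylation or anionic oxy-Cope shift, and C5 keeps its configuration.

Step 8
Reactants: 15 (4R)-quinol methyl ether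
Product: 18 (2S,3S,5R)-5,7-dimethoxy-3-methyl-5-(prop-2-en-1-yl)-2-(3,4,5-trimethoxyphenyl)-3,5-dihydro-1-benzofuran-6(2H)-one (target), via free benzylic alcohol 16 (not isolated), via bicyclic hemiketal 17 (not isolated)
Conditions: HF·pyridine, THF, 0 °C → rt; then camphorsulfonic acid (10 mol %), moist CH2Cl2, rt
Reagents that add atoms: none
Why: Fluoride cleaves the silyl ether, the freed C2–OH adds to the C7a carbonyl (5-exo-trig, hemiketal 17), and acid-catalysed loss of water, re-addition of that water at C6 and loss of methanol (intramolecular alkoxy exchange of a vinylogous ester through 1,2-addition, hence with carbonyl transposition) should give the target, in which C2, C3 and C5 are retained because no bond to them is broken and the 2,3-trans relation follows from the anti alcohol.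

Compound list
1 | (R)-but-3-yn-2-ol | C[C@@H](O)C#C | starting material
2 | (2R)-but-3-yn-2-yl methanesulfonate | C[C@@H](OS(C)(=O)=O)C#C | intermediate
3 | 3,4,5-trimethoxybenzaldehyde | COc1cc(C=O)cc(OC)c1OC | starting material
4 | axially chiral buta-1,2-dien-1-yl(ethyl)zinc | CC([H])=[C@@]=C([H])[Zn]CC | intermediate
5 | (1S,2S)-2-methyl-1-(3,4,5-trimethoxyphenyl)but-3-yn-1-ol | C#C[C@H](C)[C@H](O)c1cc(OC)c(OC)c(OC)c1 | intermediate
6 | {[(1S,2S)-2-methyl-1-(3,4,5-trimethoxyphenyl)but-3-yn-1-yl]oxy}tri(propan-2-yl)silane | C#C[C@H](C)[C@H](O[Si](C(C)C)(C(C)C)C(C)C)c1cc(OC)c(OC)c(OC)c1 | intermediate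
7 | dimethyl squarate | COC1=C(OC)C(=O)C1=O | starting material
8 | lithium acetylide of 6 | [Li]C#C[C@H](C)[C@H](O[Si](C(C)C)(C(C)C)C(C)C)c1cc(OC)c(OC)c(OC)c1 | intermediate
9 | 4-alkynyl-4-hydroxy-2,3-dimethoxycyclobut-2-en-1-one (ring carbinol unassigned, both epimers) | COC1=C(OC)C(O)(C#C[C@H](C)[C@H](O[Si](C(C)C)(C(C)C)C(C)C)c2cc(OC)c(OC)c(OC)c2)C1=O | intermediate
10 | enynylketene, alkynyl cis to the ketenyl group | O=C=C(OC)/C(OC)=C(/O)C#C[C@H](C)[C@H](O[Si](C(C)C)(C(C)C)C(C)C)c1cc(OC)c(OC)c(OC)c1 | intermediate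
11 | diradical (aryl radical at C4, phenoxyl at the C7a oxygen) | [O]c1c(OC)c(OC)c(O)[c]c1[C@H](C)[C@H](O[Si](C(C)C)(C(C)C)C(C)C)c2cc(OC)c(OC)c(OC)c2 | intermediate
12 | 2,3-dimethoxy-5-[(1S,2S)-1-(triisopropylsilyloxy)-1-(3,4,5-trimethoxyphenyl)propan-2-yl]-1,4-benzoquinone | COC1=C(OC)C(=O)C([C@H](C)[C@H](O[Si](C(C)C)(C(C)C)C(C)C)c2cc(OC)c(OC)c(OC)c2)=CC1=O | intermediate
13 | bromomagnesium alkoxide of 14 | C=CC[C@@]1(O[Mg]Br)C=C([C@H](C)[C@H](O[Si](C(C)C)(C(C)C)C(C)C)c2cc(OC)c(OC)c(OC)c2)C(=O)C(OC)=C1OC | intermediate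
14 | (4R)-4-allyl-4-hydroxy-2,3-dimethoxy-6-alkylcyclohexa-2,5-dien-1-one | C=CC[C@@]1(O)C=C([C@H](C)[C@H](O[Si](C(C)C)(C(C)C)C(C)C)c2cc(OC)c(OC)c(OC)c2)C(=O)C(OC)=C1OC | intermediate
15 | (4R)-4-allyl-2,3,4-trimethoxy-6-alkylcyclohexa-2,5-dien-1-one | C=CC[C@@]1(OC)C=C([C@H](C)[C@H](O[Si](C(C)C)(C(C)C)C(C)C)c2cc(OC)c(OC)c(OC)c2)C(=O)C(OC)=C1OC | intermediate
16 | desilylated 15 (free C2–OH) | C=CC[C@@]1(OC)C=C([C@H](C)[C@H](O)c2cc(OC)c(OC)c(OC)c2)C(=O)C(OC)=C1OC | intermediate
17 | (2S,3S,5R)-5-allyl-5,6,7-trimethoxy-3-methyl-2-aryl-3,5-dihydro-1-benzofuran-7a(2H)-ol (C7a unassigned) | C=CC[C@@]1(OC)C=C2C(O)(C(OC)=C1OC)O[C@H](c1cc(OC)c(OC)c(OC)c1)[C@H]2C | intermediate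
18 | (2S,3S,5R)-5-allyl-5,7-dimethoxy-3-methyl-2-(3,4,5-trimethoxyphenyl)-3,5-dihydro-1-benzofuran-6(2H)-one | C=CC[C@@]1(OC)C=C2C(=C(OC)C1=O)O[C@H](c1cc(OC)c(OC)c(OC)c1)[C@H]2C | target

Total step count: 8. Longest linear sequence: 8 (1 → 18); 3 and 7 enter as purchased.

Steps most likely to fail

1. Step 6. The controlling centre C3 is three bonds from C5, so face selectivity may be poor, and electron transfer from the Grignard reagent may reduce the quinone.
Fallback, from 12 back to 18: the addition is run without relying on face control. The C5-epimeric quinol F1 is separated, methylated (MeI, Ag2O) to the epimeric methyl ether F2, and closed as in step 8 to the 5-epi target F3. Irradiation of F3 (about 350–365 nm, dry benzene, rt, no nucleophile) opens the C5–C6 bond (Barton–Quinkert reaction) to the dienylketene F4. F4 recloses thermally by 6π electrocyclisation on either face of C5, so only C5 is epimerised. Compound 18 is separated and F3 is returned to the lamp.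

2. Step 8. The cation formed after loss of water is an arenium-type ion with the allyl group on its sp3 carbon. A 1,2-shift or loss of allyl would aromatise ring A, and the sequence may also stall at the hemiketal.
Fallback without acid, from 15 back to 18: EtSNa (DMF, 0 °C) removes the methyl group of the vinylogous ester by SN2 at carbon to give the vinylogous acid F5. Me3SiCHN2 then gives both enol ethers, 15 (recycled) and the transposed 2,4-dienone F6. Bu4NF frees the C2 alkoxide of F6, which replaces the C7a methoxy group by conjugate addition–elimination (5-exo-trig) to give 18.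

3. Step 5. The aryl radical at C4 of 11 may abstract the activated C2–H (1,5-hydrogen transfer) instead of receiving the hydroxyl hydrogen. That would scramble C2 or lead to cyclised side products, and some 5-exo closure may also occur.
Closed-shell fallback, from 6 back to 12: Markovnikov hydroalumination (i-Bu2AlH, Ni(dppp)Cl2 cat., THF) followed by I2 gives the 2-iodoalkene F7. Exchange with t-BuLi and addition to 7 gives the 4-alkenyl-4-hydroxycyclobutenone F8. Heating in toluene (4π opening, 6π closure of the dienylketene, tautomerisation) gives the hydroquinone F9, and Ag2O oxidises it to 12.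

Further compounds
F1 | step 6 | (4S)-4-allyl-4-hydroxy-2,3-dimethoxy-6-alkylcyclohexa-2,5-dien-1-one | C=CC[C@]1(O)C=C([C@H](C)[C@H](O[Si](C(C)C)(C(C)C)C(C)C)c2cc(OC)c(OC)c(OC)c2)C(=O)C(OC)=C1OC
F2 | step 6 | (4S)-4-allyl-2,3,4-trimethoxy-6-alkylcyclohexa-2,5-dien-1-one | C=CC[C@]1(OC)C=C([C@H](C)[C@H](O[Si](C(C)C)(C(C)C)C(C)C)c2cc(OC)c(OC)c(OC)c2)C(=O)C(OC)=C1OC
F3 | step 6 | (2S,3S,5S)-5-allyl-5,7-dimethoxy-3-methyl-2-(3,4,5-trimethoxyphenyl)-3,5-dihydro-1-benzofuran-6(2H)-one | C=CC[C@]1(OC)C=C2C(=C(OC)C1=O)O[C@H](c1cc(OC)c(OC)c(OC)c1)[C@H]2C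
F4 | step 6 | dienylketene from C5–C6 cleavage (C4=C5 geometry unassigned) | O=C=C(OC)C1=C(C=C(OC)CC=C)[C@H](C)[C@@H](c2cc(OC)c(OC)c(OC)c2)O1
F5 | step 8 | (4R)-4-allyl-3-hydroxy-2,4-dimethoxy-6-alkylcyclohexa-2,5-dien-1-one | C=CC[C@@]1(OC)C=C([C@H](C)[C@H](O[Si](C(C)C)(C(C)C)C(C)C)c2cc(OC)c(OC)c(OC)c2)C(=O)C(OC)=C1O
F6 | step 8 | (6R)-6-allyl-2,3,6-trimethoxy-4-alkylcyclohexa-2,4-dien-1-one | C=CC[C@@]1(OC)C=C([C@H](C)[C@H](O[Si](C(C)C)(C(C)C)C(C)C)c2cc(OC)c(OC)c(OC)c2)C(OC)=C(OC)C1=O
F7 | step 5 | {[(1S,2R)-3-iodo-2-methyl-1-(3,4,5-trimethoxyphenyl)but-3-en-1-yl]oxy}tri(propan-2-yl)silane | C=C(I)[C@H](C)[C@H](O[Si](C(C)C)(C(C)C)C(C)C)c1cc(OC)c(OC)c(OC)c1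
F8 | step 5 | 4-alkenyl-4-hydroxy-2,3-dimethoxycyclobut-2-en-1-one (ring carbinol unassigned) | COC1=C(OC)C(O)(C(=C)[C@H](C)[C@H](O[Si](C(C)C)(C(C)C)C(C)C)c2cc(OC)c(OC)c(OC)c2)C1=O
F9 | step 5 | 2,3-dimethoxy-5-alkylbenzene-1,4-diol | COc1c(OC)c(O)c(cc1O)[C@H](C)[C@H](O[Si](C(C)C)(C(C)C)C(C)C)c2cc(OC)c(OC)c(OC)c2
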